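1. The target 22 comes from tetralone 20 by dealkylation (BCl3) and desilylation. The carbocycle is closed last, by Friedel–Crafts acylation C1–C8a of acid 18, ortho to the methoxy group.
2. Feature: the 4-hydroxy-2-pyrone (O1', C2' carbonyl, C3', C4'–OH, C5', C6') is bonded through C6' to C5 of the benzene ring, between C4a (carrying C4H2) and C6 (carrying the 3-methylbutyl chain). C6' is therefore crowded, while C5' one atom further out is open.
3. The pyrone ring is formed first: 16 from silyl enol ether 13 and malonyl dichloride 14 (bonds C5'–C4' and O1'–C2'), while the C5 acetyl group is the only ketone in the molecule.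
4. 13 comes from ketone 12, which comes from aryl bromide 9 by Stille coupling with stannane 10; 9 comes from bromination of 8 para to the methoxy group.
5. 8 comes from arylmagnesium 6 (from 3, made from 1 and 2) and epoxy ester 5 (from 4), which supplies C3 as a single enantiomer.

Key step: step 8

Remark: the C3 oxygen is carried as a tert-butyldiphenylsilyl ether and the pyrone hydroxyl is later masked as a benzyl ether, both chosen to survive the HCl of step 8 and the Lewis acid of step 11.

Step 1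
Reactants: 1 3,5-dibromoanisole; 2 (3-methylbutyl)magnesium bromide
Product: 3 1-bromo-3-methoxy-5-(3-methylbutyl)benzene
Conditions: PdCl2(dppf) (1 mol %), THF, 0 °C → rt; 2 (1.0 equiv) added slowly to 1 (1.5 equiv)
Reagents that add atoms: none
Why: Kumada–Corriu coupling of a primary alkyl Grignard reagent with an aryl bromide; slow addition to an excess of the symmetrical dibromide should hold the reaction at mono-alkylation, and unreacted 1 can be recovered by distillation.

Step 2
Reactants: 4 ethyl (3S)-4-chloro-3-hydroxybutanoate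
Product: 5 ethyl 2-[(2S)-oxiran-2-yl]acetate
Conditions: Ag2O (1.0 equiv), 1,2-dimethoxyethane, 60 °C, dark
Reagents that add atoms: none
Why: Silver-assisted intramolecular Williamson etherification closes the epoxide without a soluble base, which would open the β,γ-epoxy ester to the 4-hydroxybut-2-enoate; no bond to the carbinol carbon is broken, so the S configuration is kept.

Step 3
Reactants: 3 1-bromo-3-methoxy-5-(3-methylbutyl)benzene; 5 ethyl 2-[(2S)-oxiran-2-yl]acetate
Product: 7 ethyl (3R)-3-hydroxy-4-[3-methoxy-5-(3-methylbutyl)phenyl]butanoate, via arylmagnesium bromide 6 (not isolated)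
Conditions: Mg, THF, reflux; then CuI (10 mol %), 5, THF, −40 → −20 °C; cold 1 M aq. HCl
Reagents that add atoms: none
Why: Grignard formation followed by copper-catalysed SN2 opening of the epoxide at its unsubstituted terminal carbon, which at −40 °C is faster than addition to the ethyl ester; the carbinol centre comes unchanged from 5 and is named R in 7 only because CH2Ar ranks below CH2CO2Et.

Step 4
Reactants: 7 ethyl (3R)-3-hydroxy-4-[3-methoxy-5-(3-methylbutyl)phenyl]butanoate
Product: 8 ethyl (3R)-3-[(tert-butyldiphenylsilyl)oxy]-4-[3-methoxy-5-(3-methylbutyl)phenyl]butanoate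
Conditions: TBDPSCl, imidazole, DMF, rt
Reagents that add atoms: tert-butyl(chloro)diphenylsilane, CC(C)(C)[Si](Cl)(c1ccccc1)c1ccccc1
Why: Imidazole-promoted silylation of a secondary alcohol under conditions that do not cause retro-aldol cleavage or elimination of the β-hydroxy ester.

Step 5
Reactants: 8 ethyl (3R)-3-[(tert-butyldiphenylsilyl)oxy]-4-[3-methoxy-5-(3-methylbutyl)phenyl]butanoate
Product: 9 ethyl (3R)-4-[2-bromo-5-methoxy-3-(3-methylbutyl)phenyl]-3-[(tert-butyldiphenylsilyl)oxy]butanoate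
Conditions: NBS (1.05 equiv), MeCN, 0 °C → rt, dark
Reagents that add atoms: N-bromosuccinimide, O=C1CCC(=O)N1Br
Why: Electrophilic aromatic bromination with NBS in acetonitrile, which is strongly para-selective for anisoles and is known to brominate 3,5-dialkylanisoles between the two alkyl groups; ionic conditions in the dark should leave the benzylic positions untouched.

Step 6
Reactants: 9 ethyl (3R)-4-[2-bromo-5-methoxy-3-(3-methylbutyl)phenyl]-3-[(tert-butyldiphenylsilyl)oxy]butanoate; 10 tributyl(1-ethoxyvinyl)stannane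
Product: 12 ethyl (3R)-4-[2-acetyl-5-methoxy-3-(3-methylbutyl)phenyl]-3-[(tert-butyldiphenylsilyl)oxy]butanoate, via aryl 1-ethoxyvinyl ether 11 (not isolated)
Conditions: Pd(P(t-Bu)3)2 (5 mol %), CsF (2.2 equiv), 1,4-dioxane, 80 °C; then 1 M aq. HCl, THF, rt
Reagents that add atoms: water, O
Why: Stille coupling of the di-ortho-substituted aryl bromide, made feasible by the bulky electron-rich phosphine and fluoride activation of the stannane, then acid hydrolysis of enol ether 11 to the methyl ketone under conditions the tert-butyldiphenylsilyl ether tolerates.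

Step 7
Reactants: 12 ethyl (3R)-4-[2-acetyl-5-methoxy-3-(3-methylbutyl)phenyl]-3-[(tert-butyldiphenylsilyl)oxy]butanoate
Product: 13 ethyl (3R)-3-[(tert-butyldiphenylsilyl)oxy]-4-{5-methoxy-3-(3-methylbutyl)-2-[1-(trimethylsilyloxy)ethenyl]phenyl}butanoate
Conditions: TMSOTf (1.3 equiv), Et3N (2 equiv), CH2Cl2, 0 °C; pentane, filtration, concentration; used crude
Reagents that add atoms: trimethylsilyl trifluoromethanesulfonate, C[Si](C)(C)OS(=O)(=O)C(F)(F)F
Why: Soft enolisation with TMSOTf and triethylamine silylates the methyl ketone, the only carbonyl group that enolises under these conditions at 0 °C, so the ethyl ester is left alone and no strong base is present that could eliminate the β-silyloxy group.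

Step 8
Reactants: 13 ethyl (3R)-3-[(tert-butyldiphenylsilyl)oxy]-4-{5-methoxy-3-(3-methylbutyl)-2-[1-(trimethylsilyloxy)ethenyl]phenyl}butanoate; 14 malonyl dichloride
Product: 16 ethyl (3R)-3-[(tert-butyldiphenylsilyl)oxy]-4-[2-(4-hydroxy-2-oxo-2H-pyran-6-yl)-5-methoxy-3-(3-methylbutyl)phenyl]butanoate, via 3,5-dioxo acid chloride 15 (not isolated)
Conditions: 14 (1.1 equiv), Et2O, −78 °C → rt
Reagents that add atoms: none
Why: Malonyl dichloride (as such or as chlorocarbonylketene formed from it by loss of HCl) acylates the open terminal methylene carbon of silyl enol ether 13 (C5'–C4'), and chloride removes the trimethylsilyl group to give the 3,5-dioxo acid chloride 15. The enol oxygen of the aryl ketone in 15 then attacks the remaining acid chloride (O1'–C2') in a 6-exo-trig lactonisation, and tautomerisation of the pyran-2,4-dione gives the 4-hydroxy-2-pyrone ring of 16. The closest known reaction is the annulation of ketone trimethylsilyl enol ethers with malonyl dichloride to 6-substituted 4-hydroxy-2-pyrones (Effenberger-type pyrone synthesis). No stereocentre is formed, and the C3 silyloxy centre is remote and not affected. The step needs C- before O-acylation and reaction of the ketone-derived enol ether alone: the soft terminal carbon is the site at which a silyl enol ether meets an acid chloride, the ester was not silylated in step 7, and no bond is made at the crowded C6' between the C4a and C6 alkyl groups. The acid-stable tert-butyldiphenylsilyl ether and the ethyl ester should tolerate the one equivalent of HCl released in ether at low temperature.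

Step 9
Reactants: 16 ethyl (3R)-3-[(tert-butyldiphenylsilyl)oxy]-4-[2-(4-hydroxy-2-oxo-2H-pyran-6-yl)-5-methoxy-3-(3-methylbutyl)phenyl]butanoate
Product: 17 ethyl (3R)-4-{2-[4-(benzyloxy)-2-oxo-2H-pyran-6-yl]-5-methoxy-3-(3-methylbutyl)phenyl}-3-[(tert-butyldiphenylsilyl)oxy]butanoate
Conditions: BnOH, PPh3, DIAD, THF, 0 °C → rt
Reagents that add atoms: benzyl alcohol, OCc1ccccc1
Why: Mitsunobu alkylation of the acidic pyrone hydroxyl (a vinylogous carboxylic acid) should give clean O-alkylation at the C4' oxygen and removes the acidic, nucleophilic enol before the acid chloride is made.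

Step 10
Reactants: 17 ethyl (3R)-4-{2-[4-(benzyloxy)-2-oxo-2H-pyran-6-yl]-5-methoxy-3-(3-methylbutyl)phenyl}-3-[(tert-butyldiphenylsilyl)oxy]butanoate
Product: 18 (3R)-4-{2-[4-(benzyloxy)-2-oxo-2H-pyran-6-yl]-5-methoxy-3-(3-methylbutyl)phenyl}-3-[(tert-butyldiphenylsilyl)oxy]butanoic acid
Conditions: Me3SnOH (5 equiv), 1,2-dichloroethane, 70 °C; 1 M aq. HCl wash
Reagents that add atoms: trimethyltin hydroxide, C[Sn](C)(C)O
Why: Ester cleavage with Me3SnOH under essentially neutral conditions, chosen because free hydroxide could open the alkoxypyrone or eliminate the β-silyloxy group.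

Step 11
Reactants: 18 (3R)-4-{2-[4-(benzyloxy)-2-oxo-2H-pyran-6-yl]-5-methoxy-3-(3-methylbutyl)phenyl}-3-[(tert-butyldiphenylsilyl)oxy]butanoic acid
Product: 20 (3R)-5-[4-(benzyloxy)-2-oxo-2H-pyran-6-yl]-3-[(tert-butyldiphenylsilyl)oxy]-8-methoxy-6-(3-methylbutyl)-3,4-dihydronaphthalen-1(2H)-one, via acid chloride 19 (not isolated)
Conditions: 1-chloro-N,N,2-trimethylprop-1-en-1-amine (Ghosez reagent), CH2Cl2, 0 °C; then SnCl4 (1.2 equiv), CH2Cl2, −78 → −20 °C
Reagents that add atoms: none
Why: Neutral acid chloride formation followed by SnCl4-promoted intramolecular Friedel–Crafts acylation closes the six-membered ketone ring at C8a, the only ring position within reach of the chain, which is activated by the ortho methoxy group and the para alkyl chain.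

Step 12
Reactants: 20 (3R)-5-[4-(benzyloxy)-2-oxo-2H-pyran-6-yl]-3-[(tert-butyldiphenylsilyl)oxy]-8-methoxy-6-(3-methylbutyl)-3,4-dihydronaphthalen-1(2H)-one
Product: 21 (3R)-3-[(tert-butyldiphenylsilyl)oxy]-8-hydroxy-5-(4-hydroxy-2-oxo-2H-pyran-6-yl)-6-(3-methylbutyl)-3,4-dihydronaphthalen-1(2H)-one
Conditions: BCl3 (4 equiv), pentamethylbenzene (3 equiv), CH2Cl2, −78 → 0 °C; aq. work-up
Reagents that add atoms: none
Why: Boron trichloride dealkylation: the methyl ether peri to the C1 carbonyl is cleaved through a six-membered boron chelate and the benzyl vinylogous ester is cleaved with pentamethylbenzene trapping the benzyl cation, while the bulky silyl ether should survive at low temperature.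

Step 13
Reactants: 21 (3R)-3-[(tert-butyldiphenylsilyl)oxy]-8-hydroxy-5-(4-hydroxy-2-oxo-2H-pyran-6-yl)-6-(3-methylbutyl)-3,4-dihydronaphthalen-1(2H)-one
Product: 22 (3R)-3,8-dihydroxy-5-(4-hydroxy-2-oxo-2H-pyran-6-yl)-6-(3-methylbutyl)-3,4-dihydronaphthalen-1(2H)-one
Conditions: HF·pyridine, pyridine, THF, 0 °C → rt
Reagents that add atoms: none
Why: Fluoride-mediated desilylation under buffered, weakly acidic conditions avoids base-induced dehydration of the β-hydroxy ketone to a naphthol and does not touch the C3 stereocentre.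

Compound list
1 | 3,5-dibromoanisole | COc1cc(Br)cc(Br)c1 | starting material
2 | (3-methylbutyl)magnesium bromide | CC(C)CC[Mg]Br | starting material
3 | 1-bromo-3-methoxy-5-(3-methylbutyl)benzene | COc1cc(Br)cc(CCC(C)C)c1 | intermediate
4 | ethyl (3S)-4-chloro-3-hydroxybutanoate | ClC[C@@H](O)CC(=O)OCC | starting material
5 | ethyl 2-[(2S)-oxiran-2-yl]acetate | C1[C@@H](O1)CC(=O)OCC | intermediate
6 | [3-methoxy-5-(3-methylbutyl)phenyl]magnesium bromide | COc1cc([Mg]Br)cc(CCC(C)C)c1 | intermediate
7 | ethyl (3R)-3-hydroxy-4-[3-methoxy-5-(3-methylbutyl)phenyl]butanoate | CC(C)CCc1cc(OC)cc(C[C@@H](O)CC(=O)OCC)c1 | intermediate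
8 | ethyl (3R)-3-[(tert-butyldiphenylsilyl)oxy]-4-[3-methoxy-5-(3-methylbutyl)phenyl]butanoate | CC(C)CCc1cc(OC)cc(C[C@@H](O[Si](c2ccccc2)(c2ccccc2)C(C)(C)C)CC(=O)OCC)c1 | intermediate
9 | ethyl (3R)-4-[2-bromo-5-methoxy-3-(3-methylbutyl)phenyl]-3-[(tert-butyldiphenylsilyl)oxy]butanoate | CC(C)CCc1cc(OC)cc(C[C@@H](O[Si](c2ccccc2)(c2ccccc2)C(C)(C)C)CC(=O)OCC)c1Br | intermediate
10 | tributyl(1-ethoxyvinyl)stannane | CCCC[Sn](CCCC)(CCCC)C(=C)OCC | starting material
11 | ethyl (3R)-3-[(tert-butyldiphenylsilyl)oxy]-4-[2-(1-ethoxyethenyl)-5-methoxy-3-(3-methylbutyl)phenyl]butanoate | CC(C)CCc1cc(OC)cc(C[C@@H](O[Si](c2ccccc2)(c2ccccc2)C(C)(C)C)CC(=O)OCC)c1C(=C)OCC | intermediate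
12 | ethyl (3R)-4-[2-acetyl-5-methoxy-3-(3-methylbutyl)phenyl]-3-[(tert-butyldiphenylsilyl)oxy]butanoate | CC(C)CCc1cc(OC)cc(C[C@@H](O[Si](c2ccccc2)(c2ccccc2)C(C)(C)C)CC(=O)OCC)c1C(C)=O | intermediate
13 | ethyl (3R)-3-[(tert-butyldiphenylsilyl)oxy]-4-{5-methoxy-3-(3-methylbutyl)-2-[1-(trimethylsilyloxy)ethenyl]phenyl}butanoate | CC(C)CCc1cc(OC)cc(C[C@@H](O[Si](c2ccccc2)(c2ccccc2)C(C)(C)C)CC(=O)OCC)c1C(=C)O[Si](C)(C)C | intermediate
14 | malonyl dichloride | O=C(Cl)CC(=O)Cl | starting material
15 | ethyl (3R)-3-[(tert-butyldiphenylsilyl)oxy]-4-[2-(5-chloro-3,5-dioxopentanoyl)-5-methoxy-3-(3-methylbutyl)phenyl]butanoate | CC(C)CCc1cc(OC)cc(C[C@@H](O[Si](c2ccccc2)(c2ccccc2)C(C)(C)C)CC(=O)OCC)c1C(=O)CC(=O)CC(=O)Cl | intermediate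
16 | ethyl (3R)-3-[(tert-butyldiphenylsilyl)oxy]-4-[2-(4-hydroxy-2-oxo-2H-pyran-6-yl)-5-methoxy-3-(3-methylbutyl)phenyl]butanoate | CC(C)CCc1cc(OC)cc(C[C@@H](O[Si](c2ccccc2)(c2ccccc2)C(C)(C)C)CC(=O)OCC)c1-c1cc(O)cc(=O)o1 | intermediate
17 | ethyl (3R)-4-{2-[4-(benzyloxy)-2-oxo-2H-pyran-6-yl]-5-methoxy-3-(3-methylbutyl)phenyl}-3-[(tert-butyldiphenylsilyl)oxy]butanoate | CC(C)CCc1cc(OC)cc(C[C@@H](O[Si](c2ccccc2)(c2ccccc2)C(C)(C)C)CC(=O)OCC)c1-c1cc(OCc2ccccc2)cc(=O)o1 | intermediate
18 | (3R)-4-{2-[4-(benzyloxy)-2-oxo-2H-pyran-6-yl]-5-methoxy-3-(3-methylbutyl)phenyl}-3-[(tert-butyldiphenylsilyl)oxy]butanoic acid | CC(C)CCc1cc(OC)cc(C[C@@H](O[Si](c2ccccc2)(c2ccccc2)C(C)(C)C)CC(=O)O)c1-c1cc(OCc2ccccc2)cc(=O)o1 | intermediate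
19 | (3R)-4-{2-[4-(benzyloxy)-2-oxo-2H-pyran-6-yl]-5-methoxy-3-(3-methylbutyl)phenyl}-3-[(tert-butyldiphenylsilyl)oxy]butanoyl chloride | CC(C)CCc1cc(OC)cc(C[C@@H](O[Si](c2ccccc2)(c2ccccc2)C(C)(C)C)CC(=O)Cl)c1-c1cc(OCc2ccccc2)cc(=O)o1 | intermediate
20 | (3R)-5-[4-(benzyloxy)-2-oxo-2H-pyran-6-yl]-3-[(tert-butyldiphenylsilyl)oxy]-8-methoxy-6-(3-methylbutyl)-3,4-dihydronaphthalen-1(2H)-one | CC(C)CCc1cc(OC)c2c(c1-c1cc(OCc3ccccc3)cc(=O)o1)C[C@@H](O[Si](c1ccccc1)(c1ccccc1)C(C)(C)C)CC2=O | intermediate
21 | (3R)-3-[(tert-butyldiphenylsilyl)oxy]-8-hydroxy-5-(4-hydroxy-2-oxo-2H-pyran-6-yl)-6-(3-methylbutyl)-3,4-dihydronaphthalen-1(2H)-one | CC(C)CCc1cc(O)c2c(c1-c1cc(O)cc(=O)o1)C[C@@H](O[Si](c1ccccc1)(c1ccccc1)C(C)(C)C)CC2=O | intermediate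
22 | (3R)-3,8-dihydroxy-5-(4-hydroxy-2-oxo-2H-pyran-6-yl)-6-(3-methylbutyl)-3,4-dihydronaphthalen-1(2H)-one | CC(C)CCc1cc(O)c2c(c1-c1cc(O)cc(=O)o1)C[C@@H](O)CC2=O | target

Total step count: 13.
Longest linear sequence: 12 steps (from 1 through steps 1 and 3 to 13; the same length from 4 through steps 2 to 13).

Steps most likely to fail

Step 11 (Friedel–Crafts ring closure). Acylation at C8a may be slow, because the position is ortho to the methoxy group on a ring that carries the electron-poor pyronyl group. The Lewis acid may then cleave the pyrone benzyl ether, or promote loss of the C3 silyloxy group from the freshly formed β-silyloxy ketone, followed by aromatisation to a naphthol. Fallback: set out from acid 18. Coupling with dimethylamine (EDC·HCl, HOBt, i-Pr2NEt, CH2Cl2) would give the N,N-dimethylamide F1. Electrophilic amide activation with Tf2O and 2-fluoropyridine in CH2Cl2 at −78 → 0 °C (an intramolecular Vilsmeier–Haack-type acylation) should close the ring to the cyclic iminium triflate F2. Aqueous NaHCO3 hydrolyses F2 to ketone 20, where the route is rejoined. The ketone is then released only at work-up, with no metal Lewis acid present.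

Step 8 (pyrone annulation). HCl may protodesilylate the enol ether back to ketone 12 faster than C-acylation, malonyl dichloride may condense with itself, or the enol oxygen may be acylated first and give open-chain esters. Fallback: set out from aryl bromide 9 and give up the annulation for a cross-coupling at C6'. Miyaura borylation (B2pin2, Pd(OAc)2, SPhos, KOAc, dioxane, 90 °C) would give the aryl pinacol boronate F3. Suzuki–Miyaura coupling (Pd(OAc)2, SPhos, K3PO4, toluene/H2O, 80 °C) with 4-(benzyloxy)-6-chloro-2H-pyran-2-one F4 would give benzyl ether 17, where the route is rejoined. F4 is made by Mitsunobu benzylation (BnOH, PPh3, DIAD, THF) of the known 6-chloro-4-hydroxy-2H-pyran-2-one.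

Step 12 (double dealkylation). In the boron-chelated ketone the C3 silyloxy group may be eliminated and the ring aromatised, the benzyl cation may alkylate the electron-rich arene or C3' of the pyrone, or demethylation may stop short. Fallback: set out from 20. Hydrogenolysis (H2, 1 atm, Pd/C, EtOAc, rt) would remove the benzyl group and give the 8-methoxy tetralone with free pyrone hydroxyl F5. Chelation-assisted demethylation with MgI2 etherate (Et2O/toluene, 50 °C) would follow, iodide attacking the methyl group of the magnesium chelate between the C1 carbonyl and the C8 oxygen. This gives 21, where the route is rejoined.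

Further compounds
F1 | step 11 | (3R)-4-{2-[4-(benzyloxy)-2-oxo-2H-pyran-6-yl]-5-methoxy-3-(3-methylbutyl)phenyl}-3-[(tert-butyldiphenylsilyl)oxy]-N,N-dimethylbutanamide | CC(C)CCc1cc(OC)cc(C[C@@H](O[Si](c2ccccc2)(c2ccccc2)C(C)(C)C)CC(=O)N(C)C)c1-c1cc(OCc2ccccc2)cc(=O)o1
F2 | step 11 | N-{(3R)-5-[4-(benzyloxy)-2-oxo-2H-pyran-6-yl]-3-[(tert-butyldiphenylsilyl)oxy]-8-methoxy-6-(3-methylbutyl)-3,4-dihydronaphthalen-1(2H)-ylidene}-N-methylmethanaminium trifluoromethanesulfonate | CC(C)CCc1cc(OC)c2c(c1-c1cc(OCc3ccccc3)cc(=O)o1)C[C@@H](O[Si](c1ccccc1)(c1ccccc1)C(C)(C)C)CC2=[N+](C)C.[O-]S(=O)(=O)C(F)(F)F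
F3 | step 8 | ethyl (3R)-3-[(tert-butyldiphenylsilyl)oxy]-4-[5-methoxy-3-(3-methylbutyl)-2-(4,4,5,5-tetramethyl-1,3,2-dioxaborolan-2-yl)phenyl]butanoate | CC(C)CCc1cc(OC)cc(C[C@@H](O[Si](c2ccccc2)(c2ccccc2)C(C)(C)C)CC(=O)OCC)c1B1OC(C)(C)C(C)(C)O1
F4 | step 8 | 4-(benzyloxy)-6-chloro-2H-pyran-2-one | O=c1cc(OCc2ccccc2)cc(Cl)o1
F5 | step 12 | (3R)-3-[(tert-butyldiphenylsilyl)oxy]-5-(4-hydroxy-2-oxo-2H-pyran-6-yl)-8-methoxy-6-(3-methylbutyl)-3,4-dihydronaphthalen-1(2H)-one | CC(C)CCc1cc(OC)c2c(c1-c1cc(O)cc(=O)o1)C[C@@H](O[Si](c1ccccc1)(c1ccccc1)C(C)(C)C)CC2=O
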